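Readings and results were computed from invented constants.

In a one-step world a flask has one time constant and one end, but the flask I hand you seems to have two uses for its reagent, so I follow one reagent molecule.

| flask | starting material | reagent | second substrate | catalyst | remark | time |
|---|---|---|---|---|---|---|
| ash | 0.14 M | 0.168 M | 0.094 M | 6 mM | run made earlier |  |
| alder | 0.14 M | 0.168 M | 0.21 M | 6 mM | run made earlier |  |
| flask | 0.14 M | 0.168 M | 0.140 M | 6.0 mM |  | 50 min |

| run | time / min | target / % | starting material / % |
|---|---|---|---|
| ash | 8.00 | 27 | 73 |
| ash | 15.0 | 28 | 67 |
| ash | 25.0 | 29 | 67 |
| ash | 30.0 | 32 | 70 |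
| ash | 40.0 | 27 | 70 |
| ash | 50.0 | 29 | 71 |
| ash | 60.0 | 26 | 73 |
| alder | 5.00 | 14 | 81 |
| alder | 8.00 | 21 | 81 |
| alder | 12.0 | 20 | 82 |
| alder | 15.0 | 20 | 83 |
| alder | 25.0 | 17 | 81 |
| alder | 40.0 | 11 | 91 |
| alder | 60.0 | 10 | 89 |

(scatter of a reading: 2 percentage points)

* target present at 50 min, in percent of the starting material charged
* starting material present at 50 min, in percent of the starting material charged
* concentration of reagent at 50 min, in M

The molecule's first fork is second substrate or starting material. In the alder run, with more second substrate than reagent, target reads 21 % at 8.00 min and 10 % at 60.0 min, while starting material climbs back, so target looks like a loan of reagent, and second substrate like the way out. I therefore count the surplus (excess reagent): reagent charged minus second substrate charged. Assuming the second substrate in the ash run has reacted away by 50.0 min, the target reading there comes to 0.549 of the surplus, the target's share, a figure that carries the scatter of that reading.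

This flask's surplus is 0.0280 M, so my estimate from the share is 11.0 % target once its second substrate has reacted away. I expect more than that when you sample at 50 min, with starting material making up the rest. Add no second substrate. The forecast says 16 % target, 84 % starting material and 0.02 M reagent, noting that “Consumption may be incomplete at 50 min”.

The flask gives 18.8 % target, 81.2 % starting material and 0.00807 M reagent, with 0.0144 M of dormant form beside it, which makes 0.0225 M for the two forms together.

    reagent ⇌ dormant form (K = 2.10, k = 0.0170 min⁻¹)
    second substrate + reagent + catalyst → catalyst + second product (k = 280 M⁻² min⁻¹)
    starting material + reagent + catalyst ⇌ catalyst + target (K = 19.0 M⁻¹, k = 90.0 M⁻² min⁻¹)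

In this flask at 50 min, with 14.8 % of the second substrate left, second product stands at 0.119 M, so the surplus so far is 0.0487 M, and the share makes that 19.1 % target. A neighbouring flask, the same recipe charged with 0.056 M of second substrate, has 0.0550 M of second product at 50 min. Its surplus is 0.113 M, so the share gives 44.3 % target, and that flask holds 37.8 %.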